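## Retrosynthetic overview

1. The route rests on the α-ketol unit C8(=O)–C9(O) of the cyclohexenone ring C5–C6=C7–C8–C9–C10. Target 25 comes from acetylation of ketol 24, and 24 from a one-carbon acyloin ring expansion (C10 shifts from C8 to C9, forming C9–C10) of the spiro[4.4] 1-hydroxycyclopent-2-ene-1-carbaldehyde 22.
2. 22 comes from spiro[4.4]non-6-en-8-one 17 by formyl-anion (dithiane) addition to C8, exchange of TBS for isobutyrate on the C4 oxygen, and dithiane hydrolysis.
3. 17 comes from Nazarov cyclisation (C5–C6 bond) of the cyclopentylidene propenyl ketone 15, which is made from the α-silyloxy cyclopentanone 10 by olefination, Weinreb amide formation and propenyl Grignard addition.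
4. 10 comes from (R)-4-silyloxycyclopentenone 1: cuprate addition and elimination (sets C2), α-iodination, CBS reduction (sets C4), then iodine → boron → oxygen exchange (C5 ketone).
5. Ring order: ring A (C1–C5, from 1) first; ring B as a cyclopentenone second (step 10); ring B enlarged to the cyclohexenone last (step 15).

Key step: step 15

Remarks
- Numbering used throughout: spiro carbon C5; ring A is C1H2–C2(isopropenyl)–C3H2–C4(O); ring B is C6(Me)=C7–C8–C9–C10(Me). C9 is absent before step 15.
- Assumption: 12, 13 and 15 are drawn as the E isomers at C5=C10 and 14 as the E reagent. The commercial Grignard reagent is an E/Z mixture and the olefination need not be selective, because both alkene geometries are erased in step 10.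

## Route

Step 1
Reactants: 1 (R)-4-(tert-butyldimethylsilyloxy)cyclopent-2-en-1-one; 2 isopropenylmagnesium bromide
Product: 3 (3S,4R)-3-isopropenyl-4-(tert-butyldimethylsilyloxy)cyclopentan-1-one (substituents trans)
Conditions: 2 (1.5 equiv), CuI (10 mol %), THF, −78 → −40 °C; aq. NH4Cl
Reagents that add atoms: none
Why: Copper-catalysed conjugate addition of the alkenyl Grignard reagent to the 4-silyloxycyclopentenone should occur anti to the OTBS group, which sets the isopropenyl-bearing carbon (C2 of ring A).

Step 2
Reactants: 3
Product: 4 (R)-4-isopropenylcyclopent-2-en-1-one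
Conditions: DBU (1.1 equiv), CH2Cl2, −20 → 0 °C
Reagents that add atoms: none
Why: E1cB β-elimination of the silyloxy group through the enolate on that side gives the 4-substituted cyclopentenone; low temperature and short contact are chosen to avoid γ-deprotonation at C2.

Step 3
Reactants: 4
Product: 5 (R)-2-iodo-4-isopropenylcyclopent-2-en-1-one
Conditions: I2 (1.5 equiv), pyridine/CH2Cl2 1:1, 0 °C → rt; aq. Na2S2O3
Reagents that add atoms: iodine, II
Why: α-Iodination of the enone by pyridine addition, iodination and elimination places iodine on the α-carbon, the future spiro carbon C5.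

Step 4
Reactants: 5
Product: 6 (1R,4R)-2-iodo-4-isopropenylcyclopent-2-en-1-ol (OH trans to isopropenyl)
Conditions: (S)-2-methyl-CBS-oxazaborolidine (20 mol %), catecholborane (1.5 equiv), toluene, −78 °C
Reagents that add atoms: none
Why: Corey–Bakshi–Shibata reduction, in which the 2-iodoalkenyl arm acts as the large group, so the (S)-catalyst should deliver hydride to give the (1R) carbinol (C4) under reagent control; catecholborane leaves the isopropenyl group alone.

Step 5
Reactants: 6
Product: 7 tert-butyldimethylsilyl ether of 6
Conditions: TBSCl, imidazole, DMF, rt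
Reagents that add atoms: tert-butyldimethylsilyl chloride, CC(C)(C)[Si](C)(C)Cl
Why: Standard silylation of the secondary allylic alcohol; the bulky silyl ether later steers the Nazarov closure.

Step 6
Reactants: 7
Product: 10 ketone (2R,4R)-2-(tert-butyldimethylsilyloxy)-4-isopropenylcyclopentan-1-one, via alkenyllithium 8 (not isolated), via dimethyl alkenylboronate 9 (not isolated)
Conditions: t-BuLi (2.1 equiv), Et2O, −78 °C; B(OMe)3, −78 → 0 °C; 30 % H2O2, pH 7 phosphate buffer, THF, 0 °C
Reagents that add atoms: hydrogen peroxide, OO
Why: Iodine–lithium exchange, borylation and oxidation of the alkenyl C–B bond give the enol and so the ketone regiospecifically at C5; the buffered oxidation should leave the adjacent silyloxy stereocentre untouched.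

Step 7
Reactants: 10; 11 triethyl 2-phosphonopropionate
Product: 12 ethyl 2-[2-(tert-butyldimethylsilyloxy)-4-isopropenylcyclopentylidene]propanoate (ring A stereocentres as in 10; E isomer drawn)
Conditions: 11 (1.5 equiv), NaH (1.4 equiv), THF, 0 °C → rt
Reagents that add atoms: none
Why: Horner–Wadsworth–Emmons olefination of the activated α-silyloxy cyclopentanone builds the tetrasubstituted C5=C10 alkene that carries the C10 methyl and C8; its geometry does not matter.

Step 8
Reactants: 12
Product: 13 N-methoxy-N-methylamide corresponding to 12
Conditions: MeNHOMe·HCl, AlMe3, CH2Cl2, 0 → 40 °C; aq. Rochelle salt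
Reagents that add atoms: N,O-dimethylhydroxylamine hydrochloride, CNOC.Cl
Why: Aminolysis of the hindered ester by the aluminium amide gives the Weinreb amide; silyl ether and alkenes are inert.

Step 9
Reactants: 13; 14 1-propenylmagnesium bromide
Product: 15 cyclopentylidene propenyl ketone, (E)-2-[2-(tert-butyldimethylsilyloxy)-4-isopropenylcyclopentylidene]hex-4-en-3-one
Conditions: 14 (2 equiv), THF, −20 → 0 °C; aq. NH4Cl
Reagents that add atoms: none
Why: Grignard addition to the Weinreb amide stops at the chelated tetrahedral intermediate and releases the cross-conjugated dienone on work-up; conjugate addition is blocked by the β,β-disubstitution.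

Step 10
Reactants: 15
Product: 17 spiro enone (2S,4R,5R,10S)-4-(tert-butyldimethylsilyloxy)-2-isopropenyl-6,10-dimethylspiro[4.4]non-6-en-8-one, via aluminium dienolate 16 (not isolated)
Conditions: EtAlCl2 (2.5 equiv), CH2Cl2, −78 → 0 °C; AcOH/THF at −78 °C, then aq. Rochelle salt
Reagents that add atoms: none
Why: Nazarov cyclisation (conrotatory 4π closure of the aluminium-bound hydroxypentadienyl cation) should form C5–C6 on the face of the cyclopentylidene opposite the pseudo-axial C4–OTBS group, giving the (5R) spiro centre; the alkylaluminium takes up the proton lost from C6, and protonation of dienolate 16 at C10 from the face away from C4 should place the C10 methyl cis to C4.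

Step 11
Reactants: 17; 18 1,3-dithiane
Product: 19 tertiary allylic alcohol: 17 with 1,3-dithian-2-yl and OH on C8 (OH cis to the C10 methyl)
Conditions: 18 (1.5 equiv), n-BuLi, THF, −30 °C; then 17, −78 → −40 °C; aq. NH4Cl
Reagents that add atoms: none
Why: Corey–Seebach formyl-anion addition goes 1,2 at the β,β-disubstituted enone and should enter C8 from the ring face opposite the adjacent C10 methyl.

Step 12
Reactants: 19
Product: 20 diol (C4–OH secondary, C8–OH tertiary)
Conditions: TBAF, THF, rt → 50 °C
Reagents that add atoms: none
Why: Fluoride desilylation of the hindered secondary TBS ether; dithiane, alkenes and the tertiary alcohol are unaffected.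

Step 13
Reactants: 20
Product: 21 C4 isobutyrate of 20
Conditions: (i-PrCO)2O, Et3N, DMAP (cat.), CH2Cl2, rt
Reagents that add atoms: isobutyric anhydride, CC(C)C(=O)OC(=O)C(C)C
Why: DMAP-catalysed acylation should be selective for the secondary C4 hydroxyl over the tertiary allylic C8 hydroxyl, which is flanked by the dithiane and the C10 methine.

Step 14
Reactants: 21
Product: 22 spiro[4.4] α-hydroxy aldehyde (C8 bears OH and CHO; OH cis to the C10 methyl)
Conditions: MeI, CaCO3, MeCN/H2O 9:1, 45 °C
Reagents that add atoms: water, O
Why: Alkylative hydrolysis of the dithiane (S-methylation, then hydrolysis of the sulfonium) unmasks the aldehyde under buffered, non-oxidising conditions that spare the alkenes, the ester and the tertiary allylic alcohol.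

Step 15
Reactants: 22
Product: 24 9-deacetyl target (2S,4R,5R,9R,10S)-9-hydroxy-4-isobutyryloxy-2-isopropenyl-6,10-dimethylspiro[4.5]dec-6-en-8-one, via C9-epimeric ketol 23 (not isolated)
Conditions: MgBr2·OEt2 (1.5 equiv), CH2Cl2, 0 °C → rt; after 22 is consumed, i-Pr2NEt (2 equiv), rt
Reagents that add atoms: none
Why: Mg(II) chelates the C8 hydroxyl and the aldehyde oxygen of 22, and in this syn-periplanar chelate the C8–C10 σ bond, which stands perpendicular to the aldehyde plane, shifts suprafacially with its electron pair to the formyl carbon C9 while C8 becomes the carbonyl, so that C9–C10 forms with retention at C10. The closest known reaction type is the α-ketol (acyloin) rearrangement of α-hydroxy aldehydes and ketones with ring enlargement, as in the D-homoannulation of 17-hydroxy-20-oxo steroids. The six-membered ring is closed by this 1,2-shift ring expansion (C9 inserted between C8 and C10 of the cyclopentene), not by cyclisation of a chain, and is driven by the aldehyde-to-ketone change and by conjugation of the new C8=O with C6=C7. C9 is controlled in two stages: the chelate presents to C10 the aldehyde face that gives 23 (OH cis to the C10 methyl), and amine-promoted enolisation of the magnesium-bound ketol toward C9 should then equilibrate it to 24, whose OH is trans to the methyl, pseudo-equatorial and hydrogen-bonded to C8=O in the half-chair that keeps C4 away from the C6 methyl. The step needs C10, not the alkenyl carbon C7, to end up next to the carbinol carbon; C10 migration is favoured because only it develops the conjugated enone in the transition state, and a C7 shift would give the β,γ-unsaturated ketol that tautomerises through the same enediol to 24 under the amine. C10 cannot epimerise because it is not α to a carbonyl in 23 or 24.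

Step 16
Reactants: 24
Product: 25 target (2S,4R,5R,9R,10S)-9-acetoxy-4-isobutyryloxy-2-isopropenyl-6,10-dimethylspiro[4.5]dec-6-en-8-one
Conditions: Ac2O, pyridine, DMAP (cat.), CH2Cl2, 0 °C
Reagents that add atoms: acetic anhydride, CC(=O)OC(C)=O
Why: Acylation of the secondary α-ketol hydroxyl proceeds with retention at C9; low temperature limits enolisation of the α-acetoxy ketone.

## Compound list

1 | (R)-4-(tert-butyldimethylsilyloxy)cyclopent-2-en-1-one | CC(C)(C)[Si](C)(C)O[C@H]1C=CC(=O)C1 | starting material
2 | isopropenylmagnesium bromide | C=C(C)[Mg]Br | starting material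
3 | (3S,4R)-3-isopropenyl-4-(tert-butyldimethylsilyloxy)cyclopentan-1-one | C=C(C)[C@@H]1CC(=O)C[C@H]1O[Si](C)(C)C(C)(C)C | intermediate
4 | (R)-4-isopropenylcyclopent-2-en-1-one | C=C(C)[C@@H]1CC(=O)C=C1 | intermediate
5 | (R)-2-iodo-4-isopropenylcyclopent-2-en-1-one | C=C(C)[C@@H]1CC(=O)C(I)=C1 | intermediate
6 | (1R,4R)-2-iodo-4-isopropenylcyclopent-2-en-1-ol | C=C(C)[C@@H]1C[C@@H](O)C(I)=C1 | intermediate
7 | TBS ether of 6 | C=C(C)[C@@H]1C[C@@H](O[Si](C)(C)C(C)(C)C)C(I)=C1 | intermediate
8 | alkenyllithium from 7 (Li in place of I) | C=C(C)[C@@H]1C[C@@H](O[Si](C)(C)C(C)(C)C)C([Li])=C1 | intermediate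
9 | dimethyl alkenylboronate from 8 | C=C(C)[C@@H]1C[C@@H](O[Si](C)(C)C(C)(C)C)C(B(OC)OC)=C1 | intermediate
10 | (2R,4R)-2-(tert-butyldimethylsilyloxy)-4-isopropenylcyclopentan-1-one | C=C(C)[C@@H]1C[C@@H](O[Si](C)(C)C(C)(C)C)C(=O)C1 | intermediate
11 | triethyl 2-phosphonopropionate | CCOC(=O)C(C)P(=O)(OCC)OCC | starting material
12 | ethyl (E)-2-[2-(tert-butyldimethylsilyloxy)-4-isopropenylcyclopentylidene]propanoate | CCOC(=O)/C(C)=C1\C[C@H](C(C)=C)C[C@H]1O[Si](C)(C)C(C)(C)C | intermediate
13 | N-methoxy-N-methylamide of 12 | CON(C)C(=O)/C(C)=C1\C[C@H](C(C)=C)C[C@H]1O[Si](C)(C)C(C)(C)C | intermediate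
14 | 1-propenylmagnesium bromide (E drawn) | C/C=C/[Mg]Br | starting material
15 | cyclopentylidene propenyl ketone (E,E drawn) | C/C=C/C(=O)/C(C)=C1\C[C@H](C(C)=C)C[C@H]1O[Si](C)(C)C(C)(C)C | intermediate
16 | dichloroaluminium dienolate of 17 (C6=C7, C8(OAl)=C10) | C=C(C)[C@@H]1C[C@@H](O[Si](C)(C)C(C)(C)C)[C@@]2(C1)C(C)=CC(O[Al](Cl)Cl)=C2C | intermediate
17 | (2S,4R,5R,10S)-4-(tert-butyldimethylsilyloxy)-2-isopropenyl-6,10-dimethylspiro[4.4]non-6-en-8-one (core numbering, C9 absent) | C=C(C)[C@@H]1C[C@@H](O[Si](C)(C)C(C)(C)C)[C@@]2(C1)C(C)=CC(=O)[C@H]2C | intermediate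
18 | 1,3-dithiane | C1CSCSC1 | starting material
19 | C8 dithianyl carbinol of 17 (OH cis to C10 methyl) | C=C(C)[C@@H]1C[C@@H](O[Si](C)(C)C(C)(C)C)[C@@]2(C1)C(C)=C[C@](O)(C3SCCCS3)[C@H]2C | intermediate
20 | diol from 19 (C4–OH free) | C=C(C)[C@@H]1C[C@@H](O)[C@@]2(C1)C(C)=C[C@](O)(C3SCCCS3)[C@H]2C | intermediate
21 | C4 isobutyrate of 20 | C=C(C)[C@@H]1C[C@@H](OC(=O)C(C)C)[C@@]2(C1)C(C)=C[C@](O)(C3SCCCS3)[C@H]2C | intermediate
22 | spiro[4.4]nonene α-hydroxy aldehyde (key-step precursor) | C=C(C)[C@@H]1C[C@@H](OC(=O)C(C)C)[C@@]2(C1)C(C)=C[C@](O)(C=O)[C@H]2C | intermediate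
23 | C9-epimeric ketol (9S; OH cis to C10 methyl) | C=C(C)[C@@H]1C[C@@H](OC(=O)C(C)C)[C@@]2(C1)C(C)=CC(=O)[C@@H](O)[C@H]2C | intermediate
24 | 9-deacetyl target (α-hydroxy enone, 9R) | C=C(C)[C@@H]1C[C@@H](OC(=O)C(C)C)[C@@]2(C1)C(C)=CC(=O)[C@H](O)[C@H]2C | intermediate
25 | target CNP0229299.1 | C=C(C)[C@@H]1C[C@@H](OC(=O)C(C)C)[C@@]2(C1)C(C)=CC(=O)[C@H](OC(C)=O)[C@H]2C | target

## Step count and risks

Total step count: 16. Longest linear sequence: 16 (the route is linear; 2, 11, 14 and 18 are commercial reagents).

Steps most likely to fail:

1. Step 15. The shift may run through the alkenyl carbon C7 instead of C10, or C9 may not settle on the trans side: the chelate-controlled cis ketol may persist, or the amine may carry the enediol on to the 2-hydroxy-2-enone (diosphenol) tautomer. Fallback, from 22 back to 25: C9 is set by inversion instead of equilibration. Treatment of 22 with MgBr2·OEt2 alone and neutral work-up should stop at the cis ketol 23, which is isolated. Mitsunobu reaction of 23 with acetic acid (PPh3, DIAD, THF, 0 °C) then displaces the activated α-keto carbinol with inversion and gives acetate 25 directly, replacing step 16.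

2. Step 10. The cationic terminus C5 sits next to the C4–H/OTBS carbon, so a 1,2-hydride shift or deprotonation toward C4 may destroy the silyloxy stereocentre. The conrotatory closure may also show poor facial selectivity, the isopropenyl group may react with acid, and protonation at C10 may be unselective.

3. Step 7. Olefination of the hindered α-silyloxy ketone with the α-branched phosphonate may be slow, which allows enolisation toward C4 with epimerisation or silyl migration. Fallback, from 10 back to 15: the alkene is made by aldol addition and dehydration. The kinetic lithium enolate of commercial (E)-hex-4-en-3-one (LDA, THF, −78 °C) adds to 10 to give the tertiary aldol adduct F1 (mixture at C5 and C10, both lost next). Dehydration with the Burgess reagent (benzene, 50 °C) through the acidic C10–H gives dienone 15 directly, bypassing 12 and 13.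

Further compounds
F0 | step 15 | none | none
F1 | step 7 | tertiary aldol adduct of 10 with (E)-hex-4-en-3-one (mixture at C5 and C10) | C/C=C/C(=O)C(C)C1(O)C[C@H](C(C)=C)C[C@H]1O[Si](C)(C)C(C)(C)C
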